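- By the last reading of both earlier runs the target stands below its first reading and the isomer of the product above its own, so my choice for the next flask, 0.50 M of starting material with 0.150 M of protic impurity, lies between changing the charge and shortening the time.

| flask | starting material | protic impurity | remark | time |
|---|---|---|---|---|
| Monday's | 0.25 M | 0.15 M | run made earlier |  |
| Sunday's | 1 M | 0.15 M | run made earlier |  |
| flask | 0.50 M | 0.150 M |  | 10 d |

| run | time / d | target / % | isomer of the product / % |
|---|---|---|---|
| Monday's | 1.25 | 33.1 | 2.7 |
| Monday's | 3.00 | 23.6 | 3.3 |
| Monday's | 4.00 | 20.6 | 4.9 |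
| Monday's | 6.00 | 16.2 | 5.8 |
| Monday's | 8.00 | 15.3 | 7.6 |
| Monday's | 10.0 | 13.1 | 6.6 |
| Sunday's | 1.25 | 34.1 | 3.2 |
| Sunday's | 3.00 | 26.2 | 5.3 |
| Sunday's | 4.00 | 23.5 | 5.7 |
| Sunday's | 6.00 | 19.0 | 6.2 |
| Sunday's | 8.00 | 17.2 | 7.8 |
| Sunday's | 10.0 | 13.7 | 8.6 |

(standard deviation of a reading: 0.5 percentage points)

* share of target in target plus isomer of the product at 6.0 min
* share of target in target plus isomer of the product at 10 d



- I work in logarithms: L is the common logarithm of target over isomer of the product.

- Between first and last reading, L falls from 1.09 to 0.298 in Monday's run and from 1.03 to 0.202 in Sunday's, so at that pace, as read, a shrinking of the ratio by a factor of 10 takes 11.1 d and 10.6 d.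

- Their mean, 10.8 d, is my decade time: the days the ratio, as read, takes to shrink by that factor.

- At 10 d the runs differ in L by 0.0955, less than the fall of 0.791 in Monday's run, although their charges differ 4.00 times, so I leave the charge as written and treat time as the thing to shorten.

- The new charge lies midway between the two on a logarithmic scale, so I take the mean L of 0.250, which gives a share of 64.0% at 10 d.

- Carrying the mean first L back along the decade time gives 1.17, a share of 93.7% at 6.0 min, on a line drawn beyond the readings.

- The forecast gives 97% (92% to 100%), higher than my early share, and 64% (60% to 68%), and remarks: “The intercept is poorly defined”.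

- The flask gives 97.3% at 6.0 min and 65.7% at 10 d.

    starting material ⇌ target (K = 3.20, k = 0.220 h⁻¹)
    starting material ⇌ isomer of the product (K = 3.30, k = 0.00610 h⁻¹)
    2 starting material → self-condensation product (k = 0.140 L mol⁻¹ h⁻¹)
    starting material + protic impurity → quenched substrate (k = 0.920 L mol⁻¹ h⁻¹)
    starting material ⇌ dormant form (K = 0.790, k = 0.260 h⁻¹)

- The rate constant of starting material passing into target over that of its passing into isomer of the product, the selectivity factor, is 36.1, and in the flask the decade time is 2.55 d from 6.0 min to 1.00 d, shorter than the 10.2 d from then to 10.0 d, which stands beside my 10.8 d. The neighbour flask with 0.60 M of protic impurity has a decade time of 3.99 d from 6.0 min to 10 d, shorter than the flask's 7.85 d over that span, and ends at a share of 10.1%.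

The numbers in the tables stem from a simulated flask on assumed constants; the scatter is artificial.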